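**Retrosynthetic overview**
1. Target 20 ⇐ aryl bromide 17 + acrolein dimethyl acetal 18 (Heck reaction, side chain last).
2. The 1,4-benzodioxane ring of 17 ⇐ 5→6 ring expansion of the 2-(1-mesyloxyethyl)-1,3-benzodioxole 13 by a 1,2-oxygen shift (sets C-3 by inversion), with capture of the ring-expanded oxocarbenium ion by the aryl-aluminium 15 (sets C-2, trans).
3. 13 ⇐ catechol 8 + (R)-2-(mesyloxy)propanal 11, from methyl (R)-lactate 9.
4. Aryl donor 7 and catechol 8 ⇐ common 4-bromo-2,6-dimethoxyphenol 6 ⇐ resorcinol 1 (methylation, ortho-lithiation/oxidation, bromination).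
5. Ring order: both benzene rings come from resorcinol; the dioxole ring is made in step 8 and expanded to the dioxane ring in step 9.

Assumption: MeI, NBS, H2O2, MsCl and the metal reagents are treated as reagents and carry no compound number. Compound 13 is used as the mixture of epimers at the acetal carbon, which becomes sp2 in step 9.

**Step 1**
Reactants: 1 resorcinol
Product: 2 1,3-dimethoxybenzene
Conditions: MeI, K2CO3, acetone, reflux
Reagents that add atoms: iodomethane, CI
Why: Williamson ether synthesis on both phenols; no stereocentre.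

**Step 2**
Reactants: 2 1,3-dimethoxybenzene
Product: 5 2,6-dimethoxyphenol, via 2,6-dimethoxyphenyllithium 3 (not isolated), via dimethyl (2,6-dimethoxyphenyl)boronate 4 (not isolated)
Conditions: n-BuLi, THF, 0 °C → rt; B(OMe)3, −78 °C → rt; AcOH, 30% H2O2, 0 °C → rt
Reagents that add atoms: hydrogen peroxide, OO
Why: Directed ortho-metalation at C-2 between the two methoxy groups, then borylation and peroxide oxidation of the aryl boronate give the phenol.

**Step 3**
Reactants: 5 2,6-dimethoxyphenol
Product: 6 4-bromo-2,6-dimethoxyphenol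
Conditions: NBS, CH2Cl2, −40 → 0 °C
Reagents that add atoms: N-bromosuccinimide, O=C1CCC(=O)N1Br
Why: Electrophilic aromatic bromination para to the free phenol, whose ortho positions are blocked.

**Step 4**
Reactants: 6 4-bromo-2,6-dimethoxyphenol
Product: 7 5-bromo-1,2,3-trimethoxybenzene
Conditions: MeI, K2CO3, acetone, reflux
Reagents that add atoms: iodomethane, CI
Why: Williamson ether synthesis on the phenol.

**Step 5**
Reactants: 6 4-bromo-2,6-dimethoxyphenol
Product: 8 5-bromo-3-methoxybenzene-1,2-diol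
Conditions: BBr3 (1.05 equiv), CH2Cl2, −78 → 0 °C; H2O
Reagents that add atoms: none
Why: Phenol-directed Lewis-acid ether cleavage: the ArO–BBr2 formed first cleaves one neighbouring OMe intramolecularly, and the resulting cyclic catechol bromoborane is too weak a Lewis acid to cleave the second (the two OMe groups are equivalent).

**Step 6**
Reactants: 9 methyl (2R)-2-hydroxypropanoate
Product: 10 methyl (2R)-2-(methanesulfonyloxy)propanoate
Conditions: MsCl, Et3N, CH2Cl2, 0 °C
Reagents that add atoms: methanesulfonyl chloride, CS(=O)(=O)Cl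
Why: O-sulfonylation of the secondary alcohol; the C–O bond is untouched, so the R configuration is retained.

**Step 7**
Reactants: 10 methyl (2R)-2-(methanesulfonyloxy)propanoate
Product: 11 (2R)-2-(methanesulfonyloxy)propanal
Conditions: DIBAL-H (1.1 equiv), CH2Cl2, −78 °C; MeOH, aq. Rochelle salt
Reagents that add atoms: none
Why: Partial DIBAL-H reduction of the ester through the tetrahedral aluminium hemiacetal, stable at −78 °C; base-free conditions leave the stereocentre intact.

**Step 8**
Reactants: 8 5-bromo-3-methoxybenzene-1,2-diol, 11 (2R)-2-(methanesulfonyloxy)propanal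
Product: 13 6-bromo-4-methoxy-2-[(1R)-1-(methanesulfonyloxy)ethyl]-1,3-benzodioxole, via 5-bromo-3-methoxy-1,2-bis(trimethylsilyloxy)benzene 12 (not isolated)
Conditions: 8, HMDS, cat. (NH4)2SO4, 80 °C, then vacuum; 11, TMSOTf (10 mol %), CH2Cl2, −78 → 0 °C
Reagents that add atoms: none
Why: Noyori-type acetalization (bis-silyl ether + aldehyde, TMSOTf) closes the dioxole ring at low temperature without enolising the α-sulfonyloxy aldehyde; the acetal carbon forms as both epimers, which does not matter.

**Step 9**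
Reactants: 13 6-bromo-4-methoxy-2-[(1R)-1-(methanesulfonyloxy)ethyl]-1,3-benzodioxole, 7 5-bromo-1,2,3-trimethoxybenzene
Product: 17 (2S,3S)-7-bromo-5-methoxy-3-methyl-2-(3,4,5-trimethoxyphenyl)-2,3-dihydro-1,4-benzodioxine, via 3,4,5-trimethoxyphenyllithium 14 (not isolated), via dimethyl(3,4,5-trimethoxyphenyl)alane 15 (not isolated), via (3S)-7-bromo-5-methoxy-3-methyl-3H-1,4-benzodioxin-1-ium 16 (not isolated)
Conditions: 7 (2.0 equiv), n-BuLi, Et2O–PhMe, −78 °C; Me2AlCl (2.5 equiv), −78 → 0 °C; then 13, CH2Cl2, −78 → 23 °C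
Reagents that add atoms: none
Why: Proposed new method: the arylalane binds the mesylate, and this secondary, acetal-flanked sulfonate can ionise only with anchimeric help, so ring oxygen O-3 (flanked by two oxygen-bearing carbons and para to Br, hence the least delocalised and most nucleophilic oxygen) attacks C-1′ from the rear, shifts from the acetal carbon to C-1′ with inversion (1′R → 3S) and expands the dioxole to the six-membered oxocarbenium ion 16, which the aluminate [ArMe2Al–OMs]− arylates (sp2 group transferred in preference to methyl) anti to the neighbouring methyl group to set 2S (2,3-trans); a 1,2-hydride shift is disfavoured because it needs cationic character at a carbon bearing two β-oxygens, whereas oxygen participation is an SN2-type displacement; the closest known reaction types are the 1→2 alkoxy/arylthio migration of 2-O-sulfonyl glycosides with capture of the new oxocarbenium ion, the ring expansion of 2-(1-haloalkyl)-1,3-dioxolanes and -dithiolanes to dihydro-1,4-dioxins and -dithiins, the organoaluminium-promoted stereospecific pinacol-type shift of lactate-derived mesylates, and the anti-selective C-arylation of cyclic oxocarbenium ions by arylalanes.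

**Step 10**
Reactants: 17 (2S,3S)-7-bromo-5-methoxy-3-methyl-2-(3,4,5-trimethoxyphenyl)-2,3-dihydro-1,4-benzodioxine, 18 3,3-dimethoxyprop-1-ene
Product: 20 (2E)-3-[(2S,3S)-5-methoxy-3-methyl-2-(3,4,5-trimethoxyphenyl)-2,3-dihydro-1,4-benzodioxin-7-yl]prop-2-enal, via (2S,3S)-7-[(1E)-3,3-dimethoxyprop-1-en-1-yl]-5-methoxy-3-methyl-2-(3,4,5-trimethoxyphenyl)-2,3-dihydro-1,4-benzodioxine 19 (not isolated)
Conditions: Pd(OAc)2 (3 mol %), n-Bu4NOAc, K2CO3, KCl, DMF, 90 °C; then 2 M HCl, rt
Reagents that add atoms: water, O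
Why: Heck reaction of the aryl bromide with the acrolein acetal (syn insertion and syn β-hydride elimination give the E alkene), then mild acetal hydrolysis; both stereocentres are remote and untouched.

**Compound list**
1 | resorcinol (benzene-1,3-diol) | Oc1cccc(O)c1 | starting material
2 | 1,3-dimethoxybenzene | COc1cccc(OC)c1 | intermediate
3 | 2,6-dimethoxyphenyllithium (not isolated) | [Li]c1c(OC)cccc1OC | intermediate
4 | dimethyl (2,6-dimethoxyphenyl)boronate (not isolated) | COB(OC)c1c(OC)cccc1OC | intermediate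
5 | 2,6-dimethoxyphenol | COc1cccc(OC)c1O | intermediate
6 | 4-bromo-2,6-dimethoxyphenol | COc1cc(Br)cc(OC)c1O | intermediate
7 | 5-bromo-1,2,3-trimethoxybenzene | COc1cc(Br)cc(OC)c1OC | intermediate
8 | 5-bromo-3-methoxybenzene-1,2-diol | COc1cc(Br)cc(O)c1O | intermediate
9 | methyl (2R)-2-hydroxypropanoate (methyl D-lactate) | C[C@@H](O)C(=O)OC | starting material
10 | methyl (2R)-2-(methanesulfonyloxy)propanoate | C[C@@H](OS(C)(=O)=O)C(=O)OC | intermediate
11 | (2R)-2-(methanesulfonyloxy)propanal | C[C@@H](OS(C)(=O)=O)C=O | intermediate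
12 | 5-bromo-3-methoxy-1,2-bis(trimethylsilyloxy)benzene (not isolated) | COc1cc(Br)cc(O[Si](C)(C)C)c1O[Si](C)(C)C | intermediate
13 | 6-bromo-4-methoxy-2-[(1R)-1-(methanesulfonyloxy)ethyl]-1,3-benzodioxole (both epimers at C-2) | C[C@@H](OS(C)(=O)=O)C1Oc2cc(Br)cc(OC)c2O1 | intermediate
14 | 3,4,5-trimethoxyphenyllithium (not isolated) | [Li]c1cc(OC)c(OC)c(OC)c1 | intermediate
15 | dimethyl(3,4,5-trimethoxyphenyl)alane (not isolated) | C[Al](C)c1cc(OC)c(OC)c(OC)c1 | intermediate
16 | (3S)-7-bromo-5-methoxy-3-methyl-3H-1,4-benzodioxin-1-ium (not isolated) | C[C@H]1C=[O+]c2cc(Br)cc(OC)c2O1 | intermediate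
17 | (2S,3S)-7-bromo-5-methoxy-3-methyl-2-(3,4,5-trimethoxyphenyl)-2,3-dihydro-1,4-benzodioxine (trans) | COc1cc([C@@H]2Oc3cc(Br)cc(OC)c3O[C@H]2C)cc(OC)c1OC | intermediate
18 | 3,3-dimethoxyprop-1-ene (acrolein dimethyl acetal) | C=CC(OC)OC | starting material
19 | (2S,3S)-7-[(1E)-3,3-dimethoxyprop-1-en-1-yl]-5-methoxy-3-methyl-2-(3,4,5-trimethoxyphenyl)-2,3-dihydro-1,4-benzodioxine (not isolated) | COc1cc([C@@H]2Oc3cc(/C=C/C(OC)OC)cc(OC)c3O[C@H]2C)cc(OC)c1OC | intermediate
20 | (2E)-3-[(2S,3S)-5-methoxy-3-methyl-2-(3,4,5-trimethoxyphenyl)-2,3-dihydro-1,4-benzodioxin-7-yl]prop-2-enal | COc1cc([C@@H]2Oc3cc(/C=C/C=O)cc(OC)c3O[C@H]2C)cc(OC)c1OC | target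

**Totals**
Total step count: 10. Longest linear sequence: 7 steps (steps 1, 2, 3, 5, 8, 9, 10, from resorcinol). Step 4 and steps 6–7 are side branches.

**Three steps most likely to fail**

Step 9 (the proposed ring expansion). Risks: migration of the other ring oxygen (regioisomeric benzodioxane), a competing 1,2-hydride shift, methyl instead of aryl transfer, or sluggish ionisation of the mesylate. The fallback uses known chemistry, sets out from 8 and comes back at 17. Catechol 8 is silylated at its less hindered 1-OH (TBSCl, imidazole, DMF, 0 °C) to give 4-bromo-2-[(tert-butyldimethylsilyl)oxy]-6-methoxyphenol F1. A Mitsunobu reaction of the remaining central phenol with 9 (PPh3, DIAD, THF) gives, with inversion, methyl (2S)-2-{4-bromo-2-[(tert-butyldimethylsilyl)oxy]-6-methoxyphenoxy}propanoate F2. DIBAL-H at −78 °C gives (2S)-2-{4-bromo-2-[(tert-butyldimethylsilyl)oxy]-6-methoxyphenoxy}propanal F3. This is treated with (3,4,5-trimethoxyphenyl)magnesium bromide F4 (from 7 and Mg in THF) to give (1RS,2S)-2-{4-bromo-2-[(tert-butyldimethylsilyl)oxy]-6-methoxyphenoxy}-1-(3,4,5-trimethoxyphenyl)propan-1-ol F5 as both carbinol epimers. TBAF frees 5-bromo-2-{[(1RS,2S)-1-hydroxy-1-(3,4,5-trimethoxyphenyl)propan-2-yl]oxy}-3-methoxyphenol F6. Acid (Amberlyst-15 or cat. TsOH, toluene) then closes the ring through the benzylic cation, which the phenol attacks anti to the methyl group, so both epimers converge on trans-17.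

Step 8 (acetalization of the sensitive α-mesyloxy aldehyde). Risks: slow ring closure through an electron-poor oxocarbenium ion, enolisation or loss of MsOH. The fallback sets out from 8 and comes back at 13. Transacetalization of 8 with 1,1-dimethoxyacetone (cat. TsOH, toluene, 90 °C, MeOH distilled off) gives 1-(6-bromo-4-methoxy-1,3-benzodioxol-2-yl)ethan-1-one F7. CBS reduction ((S)-Me-CBS, BH3·SMe2, THF, −20 °C; the acetal carbon is the large group) gives (1R)-1-(6-bromo-4-methoxy-1,3-benzodioxol-2-yl)ethan-1-ol F8. Mesylation (MsCl, Et3N) gives 13. Here the stereocentre comes from catalytic asymmetric reduction instead of the chiral pool.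

Step 10 (Heck reaction on an electron-rich aryl bromide). Risks: slow oxidative addition, or the 3-arylpropanoate by-product. The fallback sets out from 17 and comes back at 20. Bromine–lithium exchange (n-BuLi, THF, −78 °C) gives [(2S,3S)-5-methoxy-3-methyl-2-(3,4,5-trimethoxyphenyl)-2,3-dihydro-1,4-benzodioxin-7-yl]lithium F9. Quenching with DMF gives (2S,3S)-5-methoxy-3-methyl-2-(3,4,5-trimethoxyphenyl)-2,3-dihydro-1,4-benzodioxine-7-carbaldehyde F10. A Wittig reaction with (triphenylphosphoranylidene)acetaldehyde (toluene, 80 °C) gives the E enal 20.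

**Further compounds**
F1 | step 9 | 4-bromo-2-[(tert-butyldimethylsilyl)oxy]-6-methoxyphenol | COc1cc(Br)cc(O[Si](C)(C)C(C)(C)C)c1O
F2 | step 9 | methyl (2S)-2-{4-bromo-2-[(tert-butyldimethylsilyl)oxy]-6-methoxyphenoxy}propanoate | C[C@H](Oc1c(OC)cc(Br)cc1O[Si](C)(C)C(C)(C)C)C(=O)OC
F3 | step 9 | (2S)-2-{4-bromo-2-[(tert-butyldimethylsilyl)oxy]-6-methoxyphenoxy}propanal | C[C@H](Oc1c(OC)cc(Br)cc1O[Si](C)(C)C(C)(C)C)C=O
F4 | step 9 | (3,4,5-trimethoxyphenyl)magnesium bromide | COc1cc([Mg]Br)cc(OC)c1OC
F5 | step 9 | (1RS,2S)-2-{4-bromo-2-[(tert-butyldimethylsilyl)oxy]-6-methoxyphenoxy}-1-(3,4,5-trimethoxyphenyl)propan-1-ol | C[C@H](Oc1c(OC)cc(Br)cc1O[Si](C)(C)C(C)(C)C)C(O)c1cc(OC)c(OC)c(OC)c1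
F6 | step 9 | 5-bromo-2-{[(1RS,2S)-1-hydroxy-1-(3,4,5-trimethoxyphenyl)propan-2-yl]oxy}-3-methoxyphenol | C[C@H](Oc1c(O)cc(Br)cc1OC)C(O)c1cc(OC)c(OC)c(OC)c1
F7 | step 8 | 1-(6-bromo-4-methoxy-1,3-benzodioxol-2-yl)ethan-1-one | CC(=O)C1Oc2cc(Br)cc(OC)c2O1
F8 | step 8 | (1R)-1-(6-bromo-4-methoxy-1,3-benzodioxol-2-yl)ethan-1-ol | C[C@@H](O)C1Oc2cc(Br)cc(OC)c2O1
F9 | step 10 | [(2S,3S)-5-methoxy-3-methyl-2-(3,4,5-trimethoxyphenyl)-2,3-dihydro-1,4-benzodioxin-7-yl]lithium | COc1cc([C@@H]2Oc3cc([Li])cc(OC)c3O[C@H]2C)cc(OC)c1OC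
F10 | step 10 | (2S,3S)-5-methoxy-3-methyl-2-(3,4,5-trimethoxyphenyl)-2,3-dihydro-1,4-benzodioxine-7-carbaldehyde | COc1cc([C@@H]2Oc3cc(C=O)cc(OC)c3O[C@H]2C)cc(OC)c1OC
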